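**Retrosynthetic overview**
1. Target ⇒ its phenol/tertiary-alcohol diol: acetylate both oxygens, then cleave only the aryl acetate.
2. Key step: that diol ⇒ an open-chain 2-formylbenzoate carrying an intact (2E,6E)-farnesyl ether. One flask does terminal-selective Markovnikov oxymercuration of the triene, and NaBH4 then removes Hg, reduces CHO and closes the lactone.
3. Formyl carbon ⇒ aryl C–H by Mg-phenoxide-directed ortho-formylation; the target's own free OH is the directing group and has only one free ortho site.
4. Aryl ether ⇒ methyl 3-O-methylgallate + (2E,6E)-farnesyl bromide, so both E-olefins are purchased.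
5. Ring order: the benzene ring is purchased; the γ-lactone is the only ring made, and it closes in the key step (step 3 of 5).

Assumption: the target has no stereocentre, so "single enantiomer" is read as the single (2E,6E) geometric isomer.
Assumption: the first-choice disconnection is taken to be last-step O-alkylation of preformed 4,5-dihydroxy-6-methoxyphthalide with a pre-oxidised (11-acetoxy) farnesyl halide; neither fragment is used here.
Assumption: compounds 1 and 2 are catalogue chemicals.

**Step 1**
Reactants: 1, methyl 3,4-dihydroxy-5-methoxybenzoate (methyl 3-O-methylgallate); 2, (2E,6E)-farnesyl bromide [(2E,6E)-1-bromo-3,7,11-trimethyldodeca-2,6,10-triene]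
Product: 3, methyl 3-hydroxy-5-methoxy-4-{[(2E,6E)-3,7,11-trimethyldodeca-2,6,10-trien-1-yl]oxy}benzoate
Conditions: 2 (1.05 equiv), KHCO3 (1.2 equiv), DMF, rt → 40 °C, dark, 16 h
Reagents that add atoms: none other than reactant 2 (farnesyl bromide, BrC/C=C(\C)CC/C=C(\C)CCC=C(C)C)
Why: Regioselective Williamson etherification: bicarbonate ionises only the 4-OH (para to CO2Me, roughly 1.5–2 pKa units more acidic than the meta 3-OH), and SN2 at the primary allylic bromide carries the 2E,6E geometry through unchanged; no stereocentre is formed.

**Step 2**
Reactants: 3
Product: 4, methyl 2-formyl-3-hydroxy-5-methoxy-4-{[(2E,6E)-3,7,11-trimethyldodeca-2,6,10-trien-1-yl]oxy}benzoate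
Conditions: anhydrous MgCl2 (3 equiv), Et3N (6 equiv), (CH2O)n (8 equiv), MeCN, 80 °C, 8–16 h; cold 5% citric acid work-up
Reagents that add atoms: formaldehyde (from paraformaldehyde), C=O
Why: Casnati–Skattebøl ortho-formylation: the Mg phenoxide delivers CH2O only to the ortho carbon (C2 is the sole free ortho site and is also para to OMe), and the Mg-chelated saligenin alkoxide, held away from the ester, is oxidised in situ by a second CH2O (Oppenauer-type hydride transfer); the buffered basic medium leaves the ester, the allyl aryl ether (both its ortho positions are blocked, so no Claisen) and the olefins untouched.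

**Step 3 (key step)**
Reactants: 4
Product: 5, 4-hydroxy-5-{[(2E,6E)-11-hydroxy-3,7,11-trimethyldodeca-2,6-dien-1-yl]oxy}-6-methoxyisobenzofuran-1(3H)-one
Conditions: Hg(OAc)2 (1.0 equiv), THF–H2O (1:1), 0 °C → rt, 1–2 h; then 3 M NaOH, NaBH4 (3 equiv), 0 °C → rt; then 1 M HCl to pH 3, 0 °C
Reagents that add atoms: water, O
Why: Proposed new method: a one-flask merger of Brown oxymercuration–demercuration with reductive lactonisation (closest known reactions: terminal-selective oxymercuration of polyprenyl esters, and NaBH4 reduction of 2-formylbenzoates to phthalides); Hg(II) attacks the most accessible distal isopropylidene (the 2,3-olefin is inductively deactivated by the allylic aryloxy group, the 6,7-olefin is flanked by two chains, and the arene is deactivated by two carbonyls with its phenol tied up in the salicylaldehyde hydrogen bond), water adds at tertiary C11 (Markovnikov; no stereocentre because C11 carries two methyls), and alkaline NaBH4 then cleaves C–Hg (the C10 radical has no 5-exo olefin partner), reduces CHO, and the benzylic alkoxide displaces methoxide from the ortho ester to close the γ-lactone (re-closed on acidification if saponified).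

**Step 4**
Reactants: 5
Product: 6, 5-{[(2E,6E)-11-acetoxy-3,7,11-trimethyldodeca-2,6-dien-1-yl]oxy}-6-methoxy-1-oxo-1,3-dihydroisobenzofuran-4-yl acetate (diacetate)
Conditions: Ac2O (6 equiv), Et3N (8 equiv), DMAP (0.5 equiv), CH2Cl2, rt, 24 h
Reagents that add atoms: acetic anhydride, CC(=O)OC(C)=O
Why: DMAP-catalysed (Steglich-type) acylation: the N-acetylpyridinium acetylates the phenol at once and the open-chain tertiary carbinol over hours; no acid is present to ionise the tertiary or allylic C–O bonds, and nothing else in 5 is nucleophilic.

**Step 5**
Reactants: 6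
Product: 7, Farnesylemefuranone F [(6E,10E)-12-[(4-hydroxy-6-methoxy-1-oxo-1,3-dihydroisobenzofuran-5-yl)oxy]-2,6,10-trimethyldodeca-6,10-dien-2-yl acetate]
Conditions: NH4OAc (10 equiv), MeOH–H2O (4:1), rt, 6 h
Reagents that add atoms: none
Why: Chemoselective solvolysis of an aryl acetate: phenoxide is a far better leaving group than a tertiary alkoxide and the tert-alkyl acetate is sterically shielded, so only the phenolic ester is cleaved; the phthalide and both E-olefins are inert to near-neutral NH4OAc.

**Compound list**
1 | methyl 3,4-dihydroxy-5-methoxybenzoate | COC(=O)c1cc(O)c(O)c(OC)c1 | starting material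
2 | (2E,6E)-farnesyl bromide | BrC/C=C(\C)CC/C=C(\C)CCC=C(C)C | starting material
3 | methyl 3-hydroxy-5-methoxy-4-[(2E,6E)-farnesyloxy]benzoate | COC(=O)c1cc(O)c(OC/C=C(\C)CC/C=C(\C)CCC=C(C)C)c(OC)c1 | intermediate
4 | methyl 2-formyl-3-hydroxy-5-methoxy-4-[(2E,6E)-farnesyloxy]benzoate | COC(=O)c1cc(OC)c(OC/C=C(\C)CC/C=C(\C)CCC=C(C)C)c(O)c1C=O | intermediate
5 | 4-hydroxy-5-{[(2E,6E)-11-hydroxy-3,7,11-trimethyldodeca-2,6-dien-1-yl]oxy}-6-methoxyisobenzofuran-1(3H)-one | COc1cc2c(c(O)c1OC/C=C(\C)CC/C=C(\C)CCCC(C)(C)O)COC2=O | intermediate
6 | diacetate of 5 (aryl acetate + tertiary acetate) | COc1cc2c(c(OC(C)=O)c1OC/C=C(\C)CC/C=C(\C)CCCC(C)(C)OC(C)=O)COC2=O | intermediate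
7 | Farnesylemefuranone F | COc1cc2c(c(O)c1OC/C=C(\C)CC/C=C(\C)CCCC(C)(C)OC(C)=O)COC2=O | target

**Totals**
Total steps: 5. Longest linear sequence: 5 (fully linear from 1; 2 is purchased).

**Three steps most likely to fail, with fallbacks**
- **Step 3** (site selectivity 10,11 vs 6,7, plus the tandem reduction/lactonisation). Fallback: give up late-stage hydration. Make the oxidised C15 unit separately from (E,E)-farnesyl acetate: terminal-selective bromohydrin (NBS, aqueous THF), epoxide, LiAlH4 opening to the tertiary alcohol, diacetylation, then selective primary deacetylation. Attach it to 1 by Mitsunobu, then run step 2 and a plain NaBH4 reductive lactonisation, which gives 7 directly.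
- **Step 2** (formylation at a crowded carbon ortho to the ester). If the saligenin alkoxide lactonises instead of being oxidised, the resulting phthalide still converges on 5 in step 3, so this is not a failure. Fallback for low reactivity: start from C2v-symmetric methyl gallate, 4-O-farnesylate, and formylate the bis-phenol (a free OH is then para to the reacting carbon and the two ortho sites are equivalent). Then methylate the one OH not locked in the salicylaldehyde hydrogen bond (MeI, K2CO3, 1 equiv) to rejoin at 4.
- **Step 1** (4-O versus 3-O selectivity on a flanked catechol OH; some C-alkylation). Fallback: remove the regiochemical question by symmetry. Mono-4-O-farnesylate methyl gallate, where only the para OH is acidic enough, then desymmetrise by mono-O-methylation (1 equiv MeI, recycle) to reach 3.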